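The runs were generated by integration for an exercise.

Slowness is what the late readings do not show: past 1.33 min, target and other capture product in the earlier runs cedar, ash and maple show no drift beyond the scatter of 1 percentage point. Each run therefore has a plateau ratio, taken here from its last 3 readings.

| flask | starting material | first nucleophile | second nucleophile | remark | time |
|---|---|---|---|---|---|
| cedar | 1 mM | 1.8 equiv | 1 equiv | run made earlier |  |
| ash | 4 mM | 1.8 equiv | 1 equiv | run made earlier |  |
| maple | 2 mM | 2.7 equiv | 1 equiv | run made earlier |  |
| flask | 2.0 mM | 1.80 equiv | 1.00 equiv |  | 4.0 min |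

| run | time / min | other capture product / % | target / % |
|---|---|---|---|
| cedar | 0.417 | 11.2 | 10.5 |
| cedar | 0.833 | 11.9 | 10.5 |
| cedar | 1.33 | 11.6 | 9.3 |
| cedar | 1.50 | 12.6 | 11.6 |
| cedar | 2.00 | 10.6 | 11.9 |
| cedar | 2.50 | 13.1 | 12.1 |
| ash | 0.167 | 15.6 | 19.2 |
| ash | 0.500 | 21.1 | 24.2 |
| ash | 0.833 | 23.1 | 21.7 |
| ash | 1.33 | 21.6 | 21.9 |
| ash | 2.00 | 23.2 | 23.3 |
| ash | 2.50 | 22.2 | 21.8 |
| maple | 0.500 | 15.4 | 22.6 |
| maple | 1.00 | 13.7 | 23.9 |
| maple | 1.33 | 15.0 | 22.4 |
| maple | 2.00 | 14.7 | 22.8 |
| maple | 2.50 | 15.5 | 21.8 |

(scatter of a reading: 1 percentage point)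

1. ratio of other capture product to target at 0.30 s
2. ratio of other capture product to target at 8.0 s
3. ratio of other capture product to target at 4.0 min



If the two nucleophiles compete in parallel, that ratio should follow their charges. Folding the charges in gives S, an apparent selectivity factor: plateau ratio of other capture product to target, times equivalents of first nucleophile over equivalents of second nucleophile. Cedar gives 1.84, ash 1.80 and maple 1.82. Cedar and ash differ in concentration, 1 mM against 4 mM, and maple carries 2.7 equiv of first nucleophile at 2 mM, so one number describes these plateau readings within their scatter. Their mean is S = 1.82.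

My own reckoning for the flask is N = S times second over first nucleophile, or 1.01 other capture product per target at 4.0 min. The readings begin at 0.167 min, so N is not offered for 0.30 s or 8.0 s. The forecast gives 0.95, 0.93 and 1.02, noting that “no run has data below 10 s”.

The flask gives 1.95 at 0.30 s, 1.06 at 8.0 s and 0.990 at 4.0 min, so the first stands at twice N and the last close to it.

    starting material → intermediate (k = 0.154 s⁻¹)
    first nucleophile + intermediate → target (k = 19500 M⁻¹ s⁻¹)
    second nucleophile + intermediate → other capture product (k = 74800 M⁻¹ s⁻¹)
    intermediate → solvolysis product (k = 217 s⁻¹)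
    second nucleophile ⇌ dormant form (K = 1.43, k = 0.564 s⁻¹)
    2 starting material → self-condensation product (k = 9.26 M⁻¹ s⁻¹)

At 0.0694 min in the flask, second nucleophile enters the dormant form, forward step by itself, at 18 times the rate at which it enters other capture product. At 4.0 min the flask holds 0.978 mM of dormant form beside second nucleophile at 34.2 % of its own charge. For a neighbour flask with 2.50 equiv of second nucleophile and the other charges as in the flask, S gives 2.53, and that neighbour shows 2.48 at 4.0 min.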